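Z, the product, held 13.1% of the J charged at 60.0 min in the blue run, less than E at 56.9%. I kept a ledger of J, in percent of the charge.

| flask | J | X | remark | time |
|---|---|---|---|---|
| blue | 0.46 M | 1 equiv | run made earlier |  |
| teal | 0.73 M | 1 equiv | run made earlier |  |
| flask | 0.33 M | 1.00 equiv |  | 80 min |

| run | time / min | J / % | Q / % | Z / % | E / % | G / % |
|---|---|---|---|---|---|---|
| blue | 5.00 | 84.0 | 3.6 | 0 | 14.5 | 0.6 |
| blue | 8.00 | 75.1 | 3.9 | 0.5 | 21.8 | 1.2 |
| blue | 15.0 | 56.9 | 5.8 | 1.3 | 32.7 | 1.9 |
| blue | 25.0 | 37.1 | 10.5 | 5.2 | 44.3 | 4.1 |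
| blue | 40.0 | 22.4 | 14.7 | 6.5 | 51.3 | 5.6 |
| blue | 60.0 | 13.7 | 15.8 | 13.1 | 56.9 | 1.2 |
| teal | 4.00 | 87.9 | 1.9 | 0 | 11.2 | 0.2 |
| teal | 12.0 | 65.5 | 5.0 | 0.1 | 27.1 | 3.2 |
| teal | 25.0 | 39.2 | 9.3 | 3.2 | 44.4 | 3.9 |
| teal | 40.0 | 23.5 | 12.4 | 8.5 | 53.3 | 4.1 |
| teal | 50.0 | 18.1 | 13.3 | 9.4 | 55.5 | 3.8 |
| teal | 60.0 | 13.8 | 12.4 | 12.5 | 55.6 | 3.2 |

(each reading ± 1 percentage point)

- given per volume of solution although it is solid: X
- the earlier runs were read with a standard deviation of 1 percentage point
- at the start none of X is in solution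

* the species that holds most of what was charged as J, at 80 min (J / Z / G / E / Q)
* the largest share itself, whichever of these holds it, in percent of the J charged

At that reading the blue run gave 0.529 for the side ratio, the J booked to Q, Z and G together per J booked to E, a selectivity factor. The teal run, charged with 0.73 M of J against 0.46 M, gave 0.505 at 60.0 min, close to it. So the two charges agreed at that time. But the blue ratio had been 0.290 at 5.00 min, lower, so I took it as a reading of one moment and not as a constant.

Over the last blue stretch J shrank by the factor 0.612. One more such stretch reaches 80 min, so I booked 8.38% of J for the flask. As a rough estimate, I held the ratio at its last blue reading although it had been rising. Splitting the remainder by it gave E 59.9%, more than the side entries together.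

The forecast said E with 57%, reasoning that “E should stay flat”. My figure stood higher than its number.

The flask gave E at 55.4%, with J 10.6%, Z 17.4%, Q 13.9% and G 2.72%.

    J + L → G (k = 0.0570 M⁻¹ min⁻¹)
    J + L ⇌ Q (K = 4.60 M⁻¹, k = 0.0900 M⁻¹ min⁻¹)
    J ⇌ E (K = 5.20, k = 0.0290 min⁻¹)
    G → Z (k = 0.0610 min⁻¹)
    X ⇌ L, rate k5*(cs5 - [L]) while solid is left; crystals form when [L] > cs5 (solubility = 0.250 M, k = 0.0660 min⁻¹)

The flask's side ratio at 80 min was 0.613, above the blue reading. The neighbour with a quarter of the J showed 0.284 at the same time, about half of the flask's, with E at 65.3%. The flask itself had not come to rest. At 800 min its E had fallen to 28.8% and its Z had risen to 63.3%, more than E, and its side ratio stood at 2.31.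

(Readings and results were computed with constants of no real substance; the scatter is artificial.)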